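The constants used here come from no measurement; the result is computed.

In a one-step world the excess would stay as the catalyst made it, but here a further step turns each product into the other, so what counts is how much of that excess the flask keeps.

    reagent + free catalyst + left-handed substrate → free catalyst + left-handed product (k1 = 6740 L² mol⁻² s⁻¹, Ea1 = 8.00 kJ mol⁻¹)
    reagent + free catalyst + right-handed substrate → free catalyst + right-handed product (k2 = 159 L² mol⁻² s⁻¹, Ea2 = 37.0 kJ mol⁻¹)
    left-handed product ⇌ right-handed product (k3 = 0.0494 s⁻¹, Ea3 = 86.0 kJ mol⁻¹)
    reagent + free catalyst → spent catalyst (k4 = 0.141 L mol⁻¹ s⁻¹, Ea4 = 67.0 kJ mol⁻¹)
    (constants at 50 °C)

| flask | left-handed substrate | reagent | free catalyst | right-handed substrate | temperature | time | remark |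
|---|---|---|---|---|---|---|---|
| summer | 0.020 M | 0.0200 M | 3.0 mM | 0.020 M | 50 °C | 40 s |  |
| noon | 0.020 M | 0.0200 M | 3.0 mM | 0.020 M | 75 °C | 40 s |  |
| autumn | 0.020 M | 0.0200 M | 3.0 mM | 0.020 M | 25 °C | 40 s |  |
| dusk | 0.020 M | 0.0200 M | 3.0 mM | 0.020 M |  | 40 s | at 25 °C until 12 s, from then on at 75 °C |

- free catalyst is single-handed; left-handed substrate and right-handed substrate are mirror images of each other, charged as a racemate, each of them at the stated concentration
- the constants hold at 50 °C; other temperatures follow from the activation energies
- an excess is the difference of the two amounts in percent of their sum
- an excess is below zero if the other one leads

- the flask with the highest excess of left-handed product over right-handed product ("all alike" if they lie within 1.5 percentage points) (summer / noon / autumn / dusk / all alike)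
- excess of left-handed product over right-handed product at the end, summer
- excess of left-handed product over right-handed product at the end, noon
- excess of left-handed product over right-handed product at the end, autumn
- excess of left-handed product over right-handed product at the end, dusk

Start with autumn, the coldest flask. How clean is the product as it forms? By my reckoning, left-handed substrate in autumn reacts 105 times as fast as right-handed substrate at equal amounts (the selectivity factor), so the first product formed in autumn carries an excess of 98.1%.

Is making or scrambling quicker? With reagent and free catalyst held at their charges, autumn's left-handed substrate has a half-life of 2.20 s. The constant of scrambling there is 0.00337 s⁻¹ in each direction, and the difference between the products falls at the sum of both directions, so it halves in 103 s. Because scrambling in autumn is so much slower, I count the making there as done at the start and reckon with scrambling by itself.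

How much then survives? Take the keeping factor: the share of an excess still standing after a time at a given temperature, the exponential of minus both constants added and multiplied by the time. For autumn over 40 s it is 76.3%, which gives 74.9%.

Summer, with its constant of 0.0494 s⁻¹, keeps 1.92%, which gives 1.83%. Summer's excess halves in 7.02 s, shorter than autumn's, so I trust this figure less. At
75 °C the constant is 0.492 s⁻¹, so noon comes to <0.001%, and dusk, hot after 12 s, to <0.001%. My pick is autumn.

The forecast also names autumn, with 75.5% there (72% to 79%). It stands above my figure for summer, at 3.9% (3% to 5%). For noon and dusk it gives 0.06% and 0.06%, each 0.02% to 0.15%, again above mine, “leaving only a trace sustained by the last product still forming”.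

The simulation gives autumn as the leader, with 75.4%, against 3.75% for summer, 0.0312% for noon and 0.0386% for dusk. Autumn has not come to rest: at 40.0 s it still holds 6.0% of its reagent charge, and its left-handed product stands at 41.2% and its right-handed product at 5.78% of the substrates charged. The same autumn flask read at 2.5 min has a keeping factor of 36.4%, which with the first product's excess gives 35.7%, and it reads 36.3%. At ten times the time the factor is 6.73%, which gives 6.60%, and autumn's excess reads 6.79%.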